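The target is closed at the C3=C4 double bond of its cyclohexa-1,3-diene ring (C1 carries CH2OBz, C5 the benzoate, C6 the free hydroxyl) by diene–ene ring-closing metathesis of an acyclic (Z)-triene, which gives the finished molecule and ethylene in one operation. The step exploits the fact that C3=C4 is the one ring alkene flanked by a stereocentre (C5) and by the C1=C2 alkene, so both partners can pre-exist as vinyl groups. The triene comes from an L-sorbose diacetonide, whose C3/C4 diol becomes C6/C5; a temporary butenolide ring locks the Z geometry of C1=C2.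

Key step: step 9

Remark: compounds 1 and 6 are taken as commercially available; acyclic intermediates carry their own locants, and "future C" refers to the ring numbering above.

Step 1
Reactants: 1 2,3:4,6-di-O-isopropylidene-α-L-sorbofuranose
Product: 2 2,3-O-isopropylidene-α-L-sorbofuranose
Conditions: AcOH/H2O (3:2), 40 °C
Reagents that add atoms: none
Why: Chemoselective acetal hydrolysis, in which the six-membered 4,6-acetal of two ordinary hydroxyls should cleave faster than the cis-fused 2,3-acetonide that engages the anomeric oxygen (as in the selective 5,6-cleavage of diacetone glucose); no stereocentre is touched.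

Step 2
Reactants: 2 2,3-O-isopropylidene-α-L-sorbofuranose
Product: 3 6-deoxy-6-iodo-2,3-O-isopropylidene-α-L-sorbofuranose
Conditions: PPh3, I2, imidazole, THF, 0 → 23 °C
Reagents that add atoms: iodine, [I][I]
Why: Appel-type iodination (SN2 on the alkoxyphosphonium ion) should be selective for the unhindered primary C6 hydroxyl, because the C1 hydroxyl is neopentyl-like next to the ketal carbon and the C4 hydroxyl is secondary.

Step 3
Reactants: 3 6-deoxy-6-iodo-2,3-O-isopropylidene-α-L-sorbofuranose
Product: 4 6-deoxy-6-iodo-2,3-O-isopropylidene-1,4-bis-O-(triethylsilyl)-α-L-sorbofuranose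
Conditions: Et3SiOTf, 2,6-lutidine, CH2Cl2, −78 → 0 °C
Reagents that add atoms: triethylsilyl trifluoromethanesulfonate, CC[Si](CC)(CC)OS(=O)(=O)C(F)(F)F
Why: Silyl ether formation with a silyl triflate and a non-nucleophilic base caps both remaining hydroxyls without displacing the primary iodide, so that only O3 is free once the ring is opened.

Step 4
Reactants: 4 6-deoxy-6-iodo-2,3-O-isopropylidene-1,4-bis-O-(triethylsilyl)-α-L-sorbofuranose
Product: 5 (3S,4R)-3-hydroxy-1,4-bis(triethylsilyloxy)hex-5-en-2-one
Conditions: Zn dust (activated), THF/H2O (4:1), ultrasound, 40 °C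
Reagents that add atoms: none
Why: Bernet–Vasella reductive fragmentation, in which zinc inserts into the C6–I bond, β-elimination of the ring oxygen forms the terminal alkene, and the hemiketal alkoxide at C2 collapses to the ketone with loss of acetone and release of O3–H; the C3 and C4 stereocentres of L-sorbose are not touched.

Step 5
Reactants: 5 (3S,4R)-3-hydroxy-1,4-bis(triethylsilyloxy)hex-5-en-2-one; 6 (triphenylphosphoranylidene)ketene
Product: 8 (5R)-5-[(1R)-1-(triethylsilyloxy)prop-2-en-1-yl]-4-[(triethylsilyloxy)methyl]furan-2(5H)-one, via ester ylide 7 (not isolated)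
Conditions: toluene, 80 °C
Reagents that add atoms: none
Why: Addition of the free hydroxyl to the cumulated ylide gives a stabilised phosphorane ester that undergoes intramolecular Wittig olefination with the adjacent ketone, and the five-membered lactone forces the future C3 carbon cis to the carbinol carbon on the new trisubstituted alkene; no new stereocentre is formed.

Step 6
Reactants: 8 (5R)-5-[(1R)-1-(triethylsilyloxy)prop-2-en-1-yl]-4-[(triethylsilyloxy)methyl]furan-2(5H)-one
Product: 10 (3R,4R,5Z)-3-(triethylsilyloxy)-5-[(triethylsilyloxy)methyl]octa-1,5,7-trien-4-ol, via lactol 9 (not isolated)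
Conditions: i-Bu2AlH, toluene, −78 °C; then Ph3PCH3Br, KN(SiMe3)2, THF, −78 → 23 °C
Reagents that add atoms: methyltriphenylphosphonium bromide, C[P+](c1ccccc1)(c1ccccc1)c1ccccc1.[Br-]
Why: Half-reduction of the lactone gives an aluminium lactolate that is methylenated in the same flask by Wittig reaction of its ring-opened (Z)-hydroxy-enal form before it can dehydrate to a furan, which frees the C4 hydroxyl and keeps the ring-derived Z geometry; a vicinal silyl shift under the basic conditions would be harmless because both silyl groups are removed next.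

Step 7
Reactants: 10 (3R,4R,5Z)-3-(triethylsilyloxy)-5-[(triethylsilyloxy)methyl]octa-1,5,7-trien-4-ol
Product: 11 (3R,4R,5Z)-5-(hydroxymethyl)octa-1,5,7-triene-3,4-diol
Conditions: Bu4NF, THF, 0 → 23 °C
Reagents that add atoms: none
Why: Fluoride-induced desilylation under non-acidic conditions spares the acid-sensitive dienyl carbinol and leaves both stereocentres and the Z alkene unchanged.

Step 8
Reactants: 11 (3R,4R,5Z)-5-(hydroxymethyl)octa-1,5,7-triene-3,4-diol
Product: 12 (3R,4R,5Z)-5-[(benzoyloxy)methyl]-4-hydroxyocta-1,5,7-trien-3-yl benzoate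
Conditions: BzCl (2.1 equiv), pyridine, CH2Cl2, −40 → −20 °C
Reagents that add atoms: benzoyl chloride, O=C(Cl)c1ccccc1
Why: Kinetically controlled acylation should take the primary hydroxyl and then the C3 hydroxyl (future C5), flanked only by a vinyl group, in preference to the C4 hydroxyl (future C6), which is shielded by the fully substituted C5 of the Z-diene and its cis-vinyl arm (allylic 1,3-strain).

Step 9
Reactants: 12 (3R,4R,5Z)-5-[(benzoyloxy)methyl]-4-hydroxyocta-1,5,7-trien-3-yl benzoate
Product: 13 [(5R,6R)-5-(benzoyloxy)-6-hydroxycyclohexa-1,3-dien-1-yl]methyl benzoate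
Conditions: second-generation Grubbs catalyst (H2IMes)(PCy3)Cl2Ru=CHPh (5 mol %), 1,4-benzoquinone (10 mol %), CH2Cl2 (0.005 M), 40 °C
Reagents that add atoms: none
Why: The ruthenium benzylidene should initiate at the monosubstituted vinyl group on the benzoate-bearing carbon (future C4), and the resulting alkylidene adds across the terminal CH=CH2 of the (Z)-diene (future C3) to a ruthenacyclobutane whose cycloreversion forms C3=C4 and, after turnover, releases ethylene. The closest known reaction type is diene–ene ring-closing olefin metathesis of sugar-derived trienes to cyclohexa-1,3-dienes. The one ring closed is the six-membered carbocycle, formed from the two terminal alkenes of a 1,7-diene relationship to give an endocyclic cis-alkene conjugated with C1=C2. No stereocentre is created; C5 and C6 come unchanged from C4 and C3 of L-sorbose. The step needs ring-size selectivity (closure onto the terminal alkene, not onto the internal trisubstituted C1=C2, which would give a cyclopentene and butadiene), secured by the much lower reactivity of the trisubstituted, allylically branched alkene, and it needs C3 cis to C6 on C1=C2, secured by the Z geometry inherited from the butenolide. High dilution should suppress cross-metathesis, and benzoquinone should suppress Ru–H isomerisation and aromatisation.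

Compound list
1 | 2,3:4,6-di-O-isopropylidene-α-L-sorbofuranose | OC[C@]12OC(C)(C)O[C@H]1[C@@H]1OC(C)(C)OC[C@@H]1O2 | starting material
2 | 2,3-O-isopropylidene-α-L-sorbofuranose | OC[C@]12OC(C)(C)O[C@H]1[C@H](O)[C@H](CO)O2 | intermediate
3 | 6-deoxy-6-iodo-2,3-O-isopropylidene-α-L-sorbofuranose | OC[C@]12OC(C)(C)O[C@H]1[C@H](O)[C@H](CI)O2 | intermediate
4 | 6-deoxy-6-iodo-2,3-O-isopropylidene-1,4-bis-O-(triethylsilyl)-α-L-sorbofuranose | CC[Si](CC)(CC)OC[C@]12OC(C)(C)O[C@H]1[C@H](O[Si](CC)(CC)CC)[C@H](CI)O2 | intermediate
5 | (3S,4R)-3-hydroxy-1,4-bis(triethylsilyloxy)hex-5-en-2-one | CC[Si](CC)(CC)OCC(=O)[C@@H](O)[C@H](O[Si](CC)(CC)CC)C=C | intermediate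
6 | (triphenylphosphoranylidene)ketene | O=C=C=P(c1ccccc1)(c1ccccc1)c1ccccc1 | starting material
7 | (3S,4R)-2-oxo-1,4-bis(triethylsilyloxy)hex-5-en-3-yl (triphenylphosphoranylidene)acetate (ester ylide) | CC[Si](CC)(CC)OCC(=O)[C@@H](OC(=O)C=P(c1ccccc1)(c1ccccc1)c1ccccc1)[C@H](O[Si](CC)(CC)CC)C=C | intermediate
8 | (5R)-5-[(1R)-1-(triethylsilyloxy)prop-2-en-1-yl]-4-[(triethylsilyloxy)methyl]furan-2(5H)-one | CC[Si](CC)(CC)OCC1=CC(=O)O[C@H]1[C@H](O[Si](CC)(CC)CC)C=C | intermediate
9 | (5R)-5-[(1R)-1-(triethylsilyloxy)prop-2-en-1-yl]-4-[(triethylsilyloxy)methyl]-2,5-dihydrofuran-2-ol (lactol, both anomers) | CC[Si](CC)(CC)OCC1=CC(O)O[C@H]1[C@H](O[Si](CC)(CC)CC)C=C | intermediate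
10 | (3R,4R,5Z)-3-(triethylsilyloxy)-5-[(triethylsilyloxy)methyl]octa-1,5,7-trien-4-ol | CC[Si](CC)(CC)OC/C(=C/C=C)[C@@H](O)[C@H](O[Si](CC)(CC)CC)C=C | intermediate
11 | (3R,4R,5Z)-5-(hydroxymethyl)octa-1,5,7-triene-3,4-diol | OC/C(=C/C=C)[C@@H](O)[C@H](O)C=C | intermediate
12 | (3R,4R,5Z)-5-[(benzoyloxy)methyl]-4-hydroxyocta-1,5,7-trien-3-yl benzoate | O=C(OC/C(=C/C=C)[C@@H](O)[C@H](OC(=O)c1ccccc1)C=C)c1ccccc1 | intermediate
13 | [(5R,6R)-5-(benzoyloxy)-6-hydroxycyclohexa-1,3-dien-1-yl]methyl benzoate | O=C(OCC1=CC=C[C@@H](OC(=O)c2ccccc2)[C@@H]1O)c1ccccc1 | target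

Total step count: 9. Longest linear sequence: 9 steps (1 to 13).

Steps most likely to fail

Step 8. The two secondary allylic hydroxyls may not be discriminated well enough, and base-mediated 1,2-benzoyl migration could scramble the acylation pattern. The fallback sets out from 11 and comes back at 12. The primary and the C4 hydroxyl, which are 1,3-related, are bridged with t-Bu2Si(OTf)2 and 2,6-lutidine in CH2Cl2 at 0 °C, since a silylene strongly prefers a 1,3-diol over a 1,2-diol; this gives the di-tert-butylsilylene acetal F1. Its only free hydroxyl is benzoylated (BzCl, pyridine, DMAP) to the silylene benzoate F2. The silylene is cleaved with HF·pyridine in THF, an acidic fluoride source that avoids acyl migration, to the diol monobenzoate F3. The primary hydroxyl of F3 is then benzoylated selectively (BzCl 1.05 equiv, 2,4,6-collidine, CH2Cl2, −40 °C) to give 12.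

Step 6. The lactolate may collapse and dehydrate to a furan (aromatisation), or ring-opening may be so slow that the ylide is consumed by deprotonation instead of olefination. The fallback sets out from 8 and comes back at 10. After the same i-Bu2AlH half-reduction, Me3SiCH2MgCl is added to the lactolate; irreversible 1,2-addition to the small equilibrium amount of hydroxy-enal gives the β-hydroxysilane diol F4. Peterson elimination with KH in THF then gives 10.

Step 5. The α-hydroxy ketone may epimerise through its enediol on heating with the basic ylide, or the hindered secondary hydroxyl may be acylated too slowly. The fallback sets out from 5 and comes back at 8. The hydroxyl is esterified with diethylphosphonoacetic acid (DCC, DMAP cat., CH2Cl2, 0 °C) to the phosphonoacetate F5. The butenolide is then closed at 23 °C by intramolecular Horner–Wadsworth–Emmons reaction with LiCl and i-Pr2NEt in MeCN, which gives 8.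

Further compounds
F1 | step 8 | (4R,5Z)-2,2-di-tert-butyl-4-[(1R)-1-hydroxyprop-2-en-1-yl]-5-(prop-2-en-1-ylidene)-1,3,2-dioxasilinane | CC(C)(C)[Si]1(C(C)(C)C)OC/C(=C/C=C)[C@H]([C@H](O)C=C)O1
F2 | step 8 | (1R)-1-[(4R,5Z)-2,2-di-tert-butyl-5-(prop-2-en-1-ylidene)-1,3,2-dioxasilinan-4-yl]prop-2-en-1-yl benzoate | CC(C)(C)[Si]1(C(C)(C)C)OC/C(=C/C=C)[C@H]([C@H](OC(=O)c2ccccc2)C=C)O1
F3 | step 8 | (3R,4R,5Z)-4-hydroxy-5-(hydroxymethyl)octa-1,5,7-trien-3-yl benzoate | OC/C(=C/C=C)[C@@H](O)[C@H](OC(=O)c1ccccc1)C=C
F4 | step 6 | (3R,4R,5Z,7RS)-3-(triethylsilyloxy)-5-[(triethylsilyloxy)methyl]-8-(trimethylsilyl)octa-1,5-diene-4,7-diol | CC[Si](CC)(CC)OC/C(=C/C(O)C[Si](C)(C)C)[C@@H](O)[C@H](O[Si](CC)(CC)CC)C=C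
F5 | step 5 | (3S,4R)-2-oxo-1,4-bis(triethylsilyloxy)hex-5-en-3-yl (diethoxyphosphoryl)acetate | CC[Si](CC)(CC)OCC(=O)[C@@H](OC(=O)CP(=O)(OCC)OCC)[C@H](O[Si](CC)(CC)CC)C=C
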